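**Plan**

- Last cuts: the three benzyl ethers and the benzyl ester (global hydrogenolysis). The ring B C2 hydroxyl is traced back to a C2 bromine (borylation, then oxidation).
- Ring B is then cut at C1–C6 and C2–C3. Its C3, C4, C5 and C6, with the ring A acyloxy group on C4 and the methyl on C6, are the diene carbons of O-acylated triacetic acid lactone after loss of CO2. C1 (ester) and C2 (Br) are the two carbons of a 3-bromopropiolate.
- Both depside C–O bonds are therefore made before the ring exists, as simple esterifications: ring A acid chloride with the lactone enol, and propiolic acid with the ring C phenol.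
- Forward: the ring A acid is built from 4-methoxy-2-methylphenol and put on the pyrone (steps 1–6). The ring C bromoalkynoate is built from orsellinic acid (steps 7–12). Ring B closes in step 13, followed by Br to OH and debenzylation (steps 14–16).
- The target has no stereocentre; the only stereogenic atoms on the route are the two bridgeheads of the transient cycloadduct, and they vanish on aromatisation.

Key step: step 13

Remark: ring B is numbered from its ester-bearing carbon (C1 ester, C2 OH, C4 ring A acyloxy, C6 methyl); ring A is the 4,5-dihydroxy-2-methoxy-6-methylbenzoyl unit and ring C the orsellinic acid unit with the free carboxyl group.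

**Route**

Step 1
Reactants: 1 4-methoxy-2-methylphenol
Product: 2 2-hydroxy-5-methoxy-3-methylbenzaldehyde
Conditions: MgCl2, Et3N, (CH2O)n, MeCN, reflux
Reagents that add atoms: paraformaldehyde (as formaldehyde), C=O
Why: Magnesium-phenoxide-directed ortho-formylation (Casnati–Skattebøl reaction) should deliver formaldehyde to the only free position ortho to the hydroxyl, a second formaldehyde oxidising the benzylic alkoxide to the aldehyde.

Step 2
Reactants: 2 2-hydroxy-5-methoxy-3-methylbenzaldehyde
Product: 3 5-methoxy-3-methylbenzene-1,2-diol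
Conditions: 30% H2O2, NaOH, H2O/THF, 0 °C to rt, N2; then 1 M HCl
Reagents that add atoms: hydrogen peroxide, OO
Why: In this Dakin oxidation the electron-rich ortho-hydroxyaryl group should migrate from carbon to oxygen in the hydroperoxide adduct and the aryl formate is saponified in the flask, with exclusion of air and prompt acidification protecting the oxidisable catechol.

Step 3
Reactants: 3 5-methoxy-3-methylbenzene-1,2-diol
Product: 4 1,2-bis(benzyloxy)-5-methoxy-3-methylbenzene
Conditions: BnBr, K2CO3, DMF, rt to 50 °C, N2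
Reagents that add atoms: benzyl bromide, BrCc1ccccc1
Why: Williamson etherification of both catechol hydroxyls with a reactive benzylic halide under carbonate base should be straightforward.

Step 4
Reactants: 4 1,2-bis(benzyloxy)-5-methoxy-3-methylbenzene
Product: 5 4,5-bis(benzyloxy)-2-methoxy-6-methylbenzaldehyde
Conditions: POCl3, DMF, 0 to 75 °C; then ice-water
Reagents that add atoms: N,N-dimethylformamide, CN(C)C=O; water, O
Why: In this Vilsmeier–Haack formylation the chloroiminium ion should attack the site para to the unflanked C1 benzyloxy group and ortho to the methoxy group, since the only other free site lies between two alkoxy groups, a position that electrophiles avoid in 1,2,4-trialkoxybenzenes.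

Step 5
Reactants: 5 4,5-bis(benzyloxy)-2-methoxy-6-methylbenzaldehyde
Product: 6 4,5-bis(benzyloxy)-2-methoxy-6-methylbenzoic acid
Conditions: NaClO2, NaH2PO4, 2-methyl-2-butene, t-BuOH/H2O, rt
Reagents that add atoms: sodium chlorite, [Na+].[O-]Cl=O
Why: Pinnick oxidation should convert the hindered, electron-rich aldehyde into the acid without touching the benzyl ethers, the alkene trapping HOCl before it can chlorinate the ring.

Step 6
Reactants: 6 4,5-bis(benzyloxy)-2-methoxy-6-methylbenzoic acid; 7 4-hydroxy-6-methyl-2H-pyran-2-one (triacetic acid lactone)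
Product: 9 6-methyl-2-oxo-2H-pyran-4-yl 4,5-bis(benzyloxy)-2-methoxy-6-methylbenzoate, via acid chloride 8 (not isolated)
Conditions: (COCl)2, DMF (cat.), CH2Cl2, 0 °C to rt, evaporate; then 7, Et3N, CH2Cl2, 0 °C to rt
Reagents that add atoms: none
Why: Acid chloride formation followed by O-acylation of the vinylogous acid at its 4-oxygen (the usual site with acid chloride and amine base) should give the enol ester, and leaving out DMAP or cyanide avoids the Fries-type acyl shift to C3.

Step 7
Reactants: 10 2,4-dihydroxy-6-methylbenzoic acid (orsellinic acid)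
Product: 11 benzyl 2,4-dihydroxy-6-methylbenzoate
Conditions: BnBr, KHCO3, DMF, rt
Reagents that add atoms: benzyl bromide, BrCc1ccccc1
Why: Bicarbonate should deprotonate only the carboxylic acid, so carboxylate alkylation gives the benzyl ester with both phenols free, and room temperature avoids decarboxylation of the resorcylic acid.

Step 8
Reactants: 11 benzyl 2,4-dihydroxy-6-methylbenzoate
Product: 12 benzyl 2-hydroxy-6-methyl-4-(prop-2-en-1-yloxy)benzoate
Conditions: allyl bromide (1.05 equiv), K2CO3, acetone, reflux
Reagents that add atoms: allyl bromide, C=CCBr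
Why: Regioselective Williamson etherification is expected because the 2-hydroxyl is locked in a hydrogen bond to the ester carbonyl, whereas the 4-hydroxyl para to the ester is more acidic and unhindered.

Step 9
Reactants: 12 benzyl 2-hydroxy-6-methyl-4-(prop-2-en-1-yloxy)benzoate
Product: 13 benzyl 2-(benzyloxy)-6-methyl-4-(prop-2-en-1-yloxy)benzoate
Conditions: BnBr, K2CO3, DMF, 60 °C
Reagents that add atoms: benzyl bromide, BrCc1ccccc1
Why: Williamson etherification of the chelated 2-phenol should proceed under these more forcing conditions, as is usual for salicylate-type hydroxyls.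

Step 10
Reactants: 13 benzyl 2-(benzyloxy)-6-methyl-4-(prop-2-en-1-yloxy)benzoate
Product: 14 benzyl 2-(benzyloxy)-4-hydroxy-6-methylbenzoate
Conditions: Pd(PPh3)4 (cat.), morpholine, THF, rt
Reagents that add atoms: none
Why: In this Tsuji–Trost deallylation zerovalent palladium should ionise the aryl allyl ether to a π-allyl palladium complex that morpholine intercepts, leaving the benzyl ether and benzyl ester untouched.

Step 11
Reactants: 14 benzyl 2-(benzyloxy)-4-hydroxy-6-methylbenzoate; 15 propiolic acid
Product: 16 benzyl 2-(benzyloxy)-6-methyl-4-(prop-2-ynoyloxy)benzoate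
Conditions: DCC, DMAP (cat.), CH2Cl2, −10 to 0 °C
Reagents that add atoms: none
Why: Steglich esterification of the single free phenol with the unhindered acid should give the aryl propiolate, the low temperature suppressing conjugate addition to the ynoate.

Step 12
Reactants: 16 benzyl 2-(benzyloxy)-6-methyl-4-(prop-2-ynoyloxy)benzoate
Product: 17 benzyl 2-(benzyloxy)-4-[(3-bromoprop-2-ynoyl)oxy]-6-methylbenzoate
Conditions: NBS, AgNO3 (10 mol %), acetone, rt, dark
Reagents that add atoms: N-bromosuccinimide, O=C1CCC(=O)N1Br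
Why: Silver-catalysed electrophilic bromination of the terminal alkyne through its silver acetylide should be fast at room temperature, so the fully protected arene should not be brominated.

Step 13
Reactants: 9 6-methyl-2-oxo-2H-pyran-4-yl 4,5-bis(benzyloxy)-2-methoxy-6-methylbenzoate; 17 benzyl 2-(benzyloxy)-4-[(3-bromoprop-2-ynoyl)oxy]-6-methylbenzoate
Product: 19 benzyl 2-(benzyloxy)-4-[(4-{[4,5-bis(benzyloxy)-2-methoxy-6-methylbenzoyl]oxy}-2-bromo-6-methylbenzoyl)oxy]-6-methylbenzoate, via bridged lactone 18 (not isolated)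
Conditions: PhCl, 130 °C, sealed tube, Ar, BHT (cat.); 17 (1.5 equiv) added in two portions
Reagents that add atoms: none
Why: A thermal, normal-demand [4+2] cycloaddition should join pyrone C3 and C6 to the two alkyne carbons to give bridged lactone 18, which fragments by retro-[4+2] loss of CO2 and so delivers the benzene ring directly. The closest known reaction type is the Diels–Alder reaction of 2-pyrones, 4-oxygenated 6-methyl-2-pyrones included, with acetylenic esters followed by CO2 extrusion to benzoates. Ring B is closed by intermolecular cycloaddition that forms C2–C3 and C1–C6 in one operation, four ring carbons coming from the pyrone and two from the alkyne. No stereocentre is created in the product, because the two bridgehead centres of racemic 18 are erased on aromatisation. One regiochemical orientation is required: pyrone C3, the nucleophilic diene terminus (β to the 4-acyloxy oxygen and vinylogous to the ring oxygen and the 6-methyl group), must bond to the electrophilic, bromine-bearing β-carbon of the ynoate, which places the ester carbon next to the methyl-bearing carbon and para to the acyloxy group. The bromine and the aryl ester both lower the alkyne LUMO, which should let the reaction run below the temperature at which either ester breaks down.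

Step 14
Reactants: 19 benzyl 2-(benzyloxy)-4-[(4-{[4,5-bis(benzyloxy)-2-methoxy-6-methylbenzoyl]oxy}-2-bromo-6-methylbenzoyl)oxy]-6-methylbenzoate
Product: 20 benzyl 2-(benzyloxy)-4-{[4-{[4,5-bis(benzyloxy)-2-methoxy-6-methylbenzoyl]oxy}-6-methyl-2-(4,4,5,5-tetramethyl-1,3,2-dioxaborolan-2-yl)benzoyl]oxy}-6-methylbenzoate
Conditions: B2pin2, PdCl2(dppf) (5 mol %), KOAc, 1,4-dioxane, 85 °C
Reagents that add atoms: bis(pinacolato)diboron, CC1(C)OB(OC1(C)C)B1OC(C)(C)C(C)(C)O1
Why: In this Miyaura borylation the ester-activated aryl bromide should add oxidatively to zerovalent palladium and acetate-assisted transmetalation with the diboron follows, KOAc being too weak a base to cleave the di-ortho-substituted aryl esters.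

Step 15
Reactants: 20 the ring B pinacol boronate
Product: 21 benzyl 2-(benzyloxy)-4-[(4-{[4,5-bis(benzyloxy)-2-methoxy-6-methylbenzoyl]oxy}-2-hydroxy-6-methylbenzoyl)oxy]-6-methylbenzoate
Conditions: NaBO3·4H2O, THF/H2O, rt
Reagents that add atoms: sodium perborate, [Na+].[O-]B1OO1
Why: Boronate oxidation (peroxide addition to boron, 1,2-aryl shift to oxygen, hydrolysis) should give the phenol at mild pH, and both depside carbonyls are flanked by two ortho substituents and should resist hydrolysis.

Step 16
Reactants: 21 the ring B phenol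
Product: 22 4-[(4-{[4,5-dihydroxy-2-methoxy-6-methylbenzoyl]oxy}-2-hydroxy-6-methylbenzoyl)oxy]-2-hydroxy-6-methylbenzoic acid (target)
Conditions: H2 (1 atm), 10% Pd/C, EtOAc/THF, rt
Reagents that add atoms: none
Why: Catalytic hydrogenolysis should cleave the three benzyl ethers and the benzyl ester in one operation, while aryl esters are inert and no halogen remains to be reduced.

**Compound list**

1 | 4-methoxy-2-methylphenol | COc1ccc(O)c(C)c1 | starting material
2 | 2-hydroxy-5-methoxy-3-methylbenzaldehyde | COc1cc(C)c(O)c(C=O)c1 | intermediate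
3 | 5-methoxy-3-methylbenzene-1,2-diol | COc1cc(C)c(O)c(O)c1 | intermediate
4 | 1,2-bis(benzyloxy)-5-methoxy-3-methylbenzene | COc1cc(C)c(OCc2ccccc2)c(OCc2ccccc2)c1 | intermediate
5 | 4,5-bis(benzyloxy)-2-methoxy-6-methylbenzaldehyde | COc1cc(OCc2ccccc2)c(OCc2ccccc2)c(C)c1C=O | intermediate
6 | 4,5-bis(benzyloxy)-2-methoxy-6-methylbenzoic acid | COc1cc(OCc2ccccc2)c(OCc2ccccc2)c(C)c1C(=O)O | intermediate
7 | 4-hydroxy-6-methyl-2H-pyran-2-one (triacetic acid lactone) | Cc1cc(O)cc(=O)o1 | starting material
8 | 4,5-bis(benzyloxy)-2-methoxy-6-methylbenzoyl chloride (not isolated) | COc1cc(OCc2ccccc2)c(OCc2ccccc2)c(C)c1C(Cl)=O | intermediate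
9 | 6-methyl-2-oxo-2H-pyran-4-yl 4,5-bis(benzyloxy)-2-methoxy-6-methylbenzoate | COc1cc(OCc2ccccc2)c(OCc2ccccc2)c(C)c1C(=O)Oc1cc(C)oc(=O)c1 | intermediate
10 | 2,4-dihydroxy-6-methylbenzoic acid (orsellinic acid) | Cc1cc(O)cc(O)c1C(=O)O | starting material
11 | benzyl 2,4-dihydroxy-6-methylbenzoate | Cc1cc(O)cc(O)c1C(=O)OCc1ccccc1 | intermediate
12 | benzyl 2-hydroxy-6-methyl-4-(prop-2-en-1-yloxy)benzoate | C=CCOc1cc(C)c(C(=O)OCc2ccccc2)c(O)c1 | intermediate
13 | benzyl 2-(benzyloxy)-6-methyl-4-(prop-2-en-1-yloxy)benzoate | C=CCOc1cc(C)c(C(=O)OCc2ccccc2)c(OCc2ccccc2)c1 | intermediate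
14 | benzyl 2-(benzyloxy)-4-hydroxy-6-methylbenzoate | Oc1cc(C)c(C(=O)OCc2ccccc2)c(OCc2ccccc2)c1 | intermediate
15 | propiolic acid (prop-2-ynoic acid) | C#CC(=O)O | starting material
16 | benzyl 2-(benzyloxy)-6-methyl-4-(prop-2-ynoyloxy)benzoate | C#CC(=O)Oc1cc(C)c(C(=O)OCc2ccccc2)c(OCc2ccccc2)c1 | intermediate
17 | benzyl 2-(benzyloxy)-4-[(3-bromoprop-2-ynoyl)oxy]-6-methylbenzoate | BrC#CC(=O)Oc1cc(C)c(C(=O)OCc2ccccc2)c(OCc2ccccc2)c1 | intermediate
18 | bridged lactone, racemic (one enantiomer drawn): 2-oxabicyclo[2.2.2]octa-5,7-dien-3-one with methyl on C1, bromine on C5, the ring C aryloxycarbonyl group on C6 and the ring A aroyloxy group on C8 (not isolated) | C[C@]12OC(=O)[C@H](C(OC(=O)c3c(OC)cc(OCc4ccccc4)c(OCc4ccccc4)c3C)=C1)C(Br)=C2C(=O)Oc1cc(C)c(C(=O)OCc2ccccc2)c(OCc2ccccc2)c1 | intermediate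
19 | benzyl 2-(benzyloxy)-4-[(4-{[4,5-bis(benzyloxy)-2-methoxy-6-methylbenzoyl]oxy}-2-bromo-6-methylbenzoyl)oxy]-6-methylbenzoate | COc1cc(OCc2ccccc2)c(OCc2ccccc2)c(C)c1C(=O)Oc1cc(C)c(C(=O)Oc2cc(C)c(C(=O)OCc3ccccc3)c(OCc3ccccc3)c2)c(Br)c1 | intermediate
20 | benzyl 2-(benzyloxy)-4-{[4-{[4,5-bis(benzyloxy)-2-methoxy-6-methylbenzoyl]oxy}-6-methyl-2-(4,4,5,5-tetramethyl-1,3,2-dioxaborolan-2-yl)benzoyl]oxy}-6-methylbenzoate | COc1cc(OCc2ccccc2)c(OCc2ccccc2)c(C)c1C(=O)Oc1cc(C)c(C(=O)Oc2cc(C)c(C(=O)OCc3ccccc3)c(OCc3ccccc3)c2)c(B2OC(C)(C)C(C)(C)O2)c1 | intermediate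
21 | benzyl 2-(benzyloxy)-4-[(4-{[4,5-bis(benzyloxy)-2-methoxy-6-methylbenzoyl]oxy}-2-hydroxy-6-methylbenzoyl)oxy]-6-methylbenzoate | COc1cc(OCc2ccccc2)c(OCc2ccccc2)c(C)c1C(=O)Oc1cc(C)c(C(=O)Oc2cc(C)c(C(=O)OCc3ccccc3)c(OCc3ccccc3)c2)c(O)c1 | intermediate
22 | 4-[(4-{[4,5-dihydroxy-2-methoxy-6-methylbenzoyl]oxy}-2-hydroxy-6-methylbenzoyl)oxy]-2-hydroxy-6-methylbenzoic acid | COc1cc(O)c(O)c(C)c1C(=O)Oc1cc(C)c(C(=O)Oc2cc(C)c(C(=O)O)c(O)c2)c(O)c1 | target

**Count and risks**

Total steps: 16. Longest linear sequence: 10 steps (steps 1–6, then 13–16; the ring C branch, steps 7–12 then 13–16, is equally long).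

Steps most likely to fail:

1. Step 13. The acyloxy group is only a weak donor on the diene, so cycloaddition may be slower than thermal oligomerisation of the bromoalkynoate, or the two regiochemical orientations may compete. Fallback, setting out from 7 and 17 and returning at 19: silylation of 7 (i-Pr3SiCl, imidazole, CH2Cl2) should give 6-methyl-4-[(triisopropylsilyl)oxy]-2H-pyran-2-one F1, a more electron-rich diene with the same polarisation. Heating F1 with 17 in toluene at 100–110 °C should give, through the bridged lactone F2 and loss of CO2, benzyl 2-(benzyloxy)-4-({2-bromo-6-methyl-4-[(triisopropylsilyl)oxy]benzoyl}oxy)-6-methylbenzoate F3. Desilylation with Bu4NF/AcOH in THF at 0 °C should free the ring B phenol benzyl 2-(benzyloxy)-4-[(2-bromo-4-hydroxy-6-methylbenzoyl)oxy]-6-methylbenzoate F4. Acylation of F4 with acid chloride 8 (Et3N, DMAP cat., CH2Cl2), the classical depside coupling, then gives 19. In this variant ring A is attached after the ring closure instead of before it.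

2. Step 14. The C–Br bond may be reduced to C–H, or transmetalation may stall at the ester-flanked position, which would remove the handle for the ring B hydroxyl. Fallback, setting out from 19 and returning at 22: palladium-catalysed C–O coupling with benzyl alcohol (Pd2(dba)3, t-BuBrettPhos, Cs2CO3, toluene, 80 °C) should give the ring B benzyl ether benzyl 2-(benzyloxy)-4-[(2-(benzyloxy)-4-{[4,5-bis(benzyloxy)-2-methoxy-6-methylbenzoyl]oxy}-6-methylbenzoyl)oxy]-6-methylbenzoate F5. Hydrogenolysis of F5 under the conditions of step 16 then removes all five benzyl groups and gives 22 without passing through boron.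

3. Step 4. The electrophile may attack the other free ring position (between the C1 benzyloxy and the methoxy group), or the reaction may stall at the doubly flanked site. Fallback, setting out from 4 and returning at 6: bromination with NBS in MeCN at 0 °C, which is more strictly para-directed and uses a smaller electrophile, should give 1,2-bis(benzyloxy)-4-bromo-5-methoxy-3-methylbenzene F6, whose isomeric purity can be checked before carbon is introduced. Bromine–lithium exchange (n-BuLi, THF, −78 °C) should give [4,5-bis(benzyloxy)-2-methoxy-6-methylphenyl]lithium F7, and quenching with CO2 followed by acidification gives acid 6 directly.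

**Further compounds**

F1 | step 13 | 6-methyl-4-[(triisopropylsilyl)oxy]-2H-pyran-2-one | Cc1cc(O[Si](C(C)C)(C(C)C)C(C)C)cc(=O)o1
F2 | step 13 | bridged lactone from F1 and 17, racemic (one enantiomer drawn), not isolated | C[C@]12OC(=O)[C@H](C(O[Si](C(C)C)(C(C)C)C(C)C)=C1)C(Br)=C2C(=O)Oc1cc(C)c(C(=O)OCc2ccccc2)c(OCc2ccccc2)c1
F3 | step 13 | benzyl 2-(benzyloxy)-4-({2-bromo-6-methyl-4-[(triisopropylsilyl)oxy]benzoyl}oxy)-6-methylbenzoate | Cc1cc(O[Si](C(C)C)(C(C)C)C(C)C)cc(Br)c1C(=O)Oc1cc(C)c(C(=O)OCc2ccccc2)c(OCc2ccccc2)c1
F4 | step 13 | benzyl 2-(benzyloxy)-4-[(2-bromo-4-hydroxy-6-methylbenzoyl)oxy]-6-methylbenzoate | Cc1cc(O)cc(Br)c1C(=O)Oc1cc(C)c(C(=O)OCc2ccccc2)c(OCc2ccccc2)c1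
F5 | step 14 | benzyl 2-(benzyloxy)-4-[(2-(benzyloxy)-4-{[4,5-bis(benzyloxy)-2-methoxy-6-methylbenzoyl]oxy}-6-methylbenzoyl)oxy]-6-methylbenzoate | COc1cc(OCc2ccccc2)c(OCc2ccccc2)c(C)c1C(=O)Oc1cc(C)c(C(=O)Oc2cc(C)c(C(=O)OCc3ccccc3)c(OCc3ccccc3)c2)c(OCc2ccccc2)c1
F6 | step 4 | 1,2-bis(benzyloxy)-4-bromo-5-methoxy-3-methylbenzene | COc1cc(OCc2ccccc2)c(OCc2ccccc2)c(C)c1Br
F7 | step 4 | [4,5-bis(benzyloxy)-2-methoxy-6-methylphenyl]lithium | [Li]c1c(OC)cc(OCc2ccccc2)c(OCc2ccccc2)c1C
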